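**Retrosynthetic overview**
1. The target is (−)-epicatechin-(4β→8)-4β-carboxymethyl-(−)-epicatechin. The last cuts are the ten benzyl groups and then the C4(upper)–C8(lower) bond, which is made by cationic coupling of an upper flavan-4-ol with the C8 position of a lower unit.
2. Lower unit: rings A, B and C are bought intact as (−)-epicatechin. C4 is oxidised with DDQ and alkylated from the β face with the ketene silyl acetal of benzyl acetate.
3. Upper unit: ring C is cut at O1–C8a and at C4a–C4. This leads back to 3,5-bis(benzyloxy)benzyne (ring A) and an acyclic (2S,3R)-2-benzyloxy-3-silyloxy-3-arylpropanal (ring B plus O1, C2, C3, C4), made by an Evans syn glycolate aldol.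
4. Enabling feature: on ring A the C5 oxygen stands next to C4a and meta to C8a. The C4a≡C8a aryne therefore takes the C2-bound oxygen at C8a only and leaves its carbanion at C4a, at six-ring distance from the C4 carbonyl. Because O1 stays on C2, the syn aldol pair becomes the 2,3-cis pair with no ionisation at benzylic C2.
5. Ring order: ring C of the upper unit is the only ring built (step 8). All other rings are carried in.

Key step: step 8

Remark on the chemistry: flavan numbering (O1, C2, C3, C4, C4a, C5 to C8, C8a) is used for both units. The carbinol carbon C4 of 17 is written without configuration, because both epimers give the same C4 cation in step 13. No other centre is left open.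

**Step 1**
Reactants: 1 3,5-bis(benzyloxy)phenol
Product: 2 2-bromo-3,5-bis(benzyloxy)phenol
Conditions: NBS (1.0 equiv), i-Pr2NH (cat.), CH2Cl2, −78 → 0 °C
Reagents that add atoms: N-bromosuccinimide O=C1CCC(=O)N1Br
Why: Ortho-selective electrophilic aromatic bromination of a phenol: the N-bromoamine formed from NBS and the amine is hydrogen-bonded to the phenol OH and delivers bromine to C2, while the alternative C4 site is shielded by two flanking benzyloxy groups.

**Step 2**
Reactants: 2 2-bromo-3,5-bis(benzyloxy)phenol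
Product: 5 3,5-bis(benzyloxy)-2-(trimethylsilyl)phenyl trifluoromethanesulfonate, via bromoaryl trimethylsilyl ether 3 (not isolated), via lithium 2-silylphenolate 4 (not isolated)
Conditions: (Me3Si)2NH, THF, 65 °C, evaporate; n-BuLi, THF, −78 °C; Tf2O, −78 °C → rt
Reagents that add atoms: hexamethyldisilazane C[Si](C)(C)N[Si](C)(C)C; trifluoromethanesulfonic anhydride O=S(=O)(OS(=O)(=O)C(F)(F)F)C(F)(F)F
Why: Standard o-silylaryl triflate sequence: O-silylation, bromine–lithium exchange, 1,3 O-to-C silyl shift (retro-Brook rearrangement) to phenolate 4 and O-triflation, all faster at −78 °C than any attack on the benzyl ethers.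

**Step 3**
Reactants: 6 (S)-4-benzyloxazolidin-2-one; 7 (benzyloxy)acetyl chloride
Product: 8 (S)-4-benzyl-3-[(benzyloxy)acetyl]oxazolidin-2-one
Conditions: Et3N, DMAP (cat.), CH2Cl2, 0 °C → rt
Reagents that add atoms: none
Why: DMAP-catalysed N-acylation of an oxazolidinone by an acid chloride, which does not touch the auxiliary stereocentre.

**Step 4**
Reactants: 8 (S)-4-benzyl-3-[(benzyloxy)acetyl]oxazolidin-2-one; 9 3,4-bis(benzyloxy)benzaldehyde
Product: 11 (S)-4-benzyl-3-{(2S,3R)-2-(benzyloxy)-3-[3,4-bis(benzyloxy)phenyl]-3-hydroxypropanoyl}oxazolidin-2-one, via Z-boron enolate 10 (not isolated)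
Conditions: Bu2BOTf, Et3N, CH2Cl2, 0 °C; 9, −78 → 0 °C; H2O2, MeOH, pH 7 buffer
Reagents that add atoms: none
Why: Evans syn aldol reaction: the Z-boron enolate 10 reacts through a closed Zimmerman–Traxler chair in which the benzyl group of the auxiliary blocks one enolate face, which sets the (2S,3R) syn pair that becomes C3 and C2 of the upper unit and leaves the two oxygens differentiated (OBn against free OH).

**Step 5**
Reactants: 11 aldol adduct
Product: 12 (2S,3R)-2-(benzyloxy)-3-[3,4-bis(benzyloxy)phenyl]-3-hydroxy-N-methoxy-N-methylpropanamide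
Conditions: MeNH(OMe)·HCl, AlMe3, THF, 0 °C → rt; aq. potassium sodium tartrate
Reagents that add atoms: N,O-dimethylhydroxylamine hydrochloride CNOC.Cl
Why: Aluminium amide transamination of the imide to the Weinreb amide, accelerated by the free β-hydroxyl group and run cold enough to avoid retro-aldol cleavage, so both stereocentres are kept and the auxiliary is recovered.

**Step 6**
Reactants: 12 Weinreb amide
Product: 13 (2S,3R)-2-(benzyloxy)-3-[3,4-bis(benzyloxy)phenyl]-N-methoxy-N-methyl-3-(triethylsilyloxy)propanamide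
Conditions: Et3SiCl, imidazole, CH2Cl2, 0 °C → rt
Reagents that add atoms: chlorotriethylsilane CC[Si](Cl)(CC)CC
Why: Routine silylation of a secondary alcohol; the triethylsilyl ether survives hydride reduction and chromatography but is cleaved by fluoride, which is what step 8 needs.

**Step 7**
Reactants: 13 silylated Weinreb amide
Product: 14 (2S,3R)-2-(benzyloxy)-3-[3,4-bis(benzyloxy)phenyl]-3-(triethylsilyloxy)propanal
Conditions: i-Bu2AlH, THF, −78 °C; aq. potassium sodium tartrate
Reagents that add atoms: none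
Why: Weinreb amide reduction: the chelated tetrahedral aluminium adduct holds until work-up, which prevents over-reduction, and the low temperature keeps the α-alkoxy stereocentre intact.

**Step 8**
Reactants: 14 (2S,3R)-2-(benzyloxy)-3-[3,4-bis(benzyloxy)phenyl]-3-(triethylsilyloxy)propanal; 5 3,5-bis(benzyloxy)-2-(trimethylsilyl)phenyl trifluoromethanesulfonate
Product: 17 (2R,3R)-3,5,7-tris(benzyloxy)-2-[3,4-bis(benzyloxy)phenyl]-3,4-dihydro-2H-chromen-4-ol as its C4 epimers, via potassium alkoxide 15 (not isolated), via 3,5-bis(benzyloxy)benzyne 16 (not isolated)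
Conditions: KF (4 equiv), 18-crown-6, THF, −20 °C → rt, 5 (1.3 equiv) added slowly; then H2O
Reagents that add atoms: none
Why: Proposed new method: fluoride strips the Et3Si group from 14 and the Me3Si group from 5, so that the proton-free alkoxide 15 and the aryne 16 (formed by loss of triflate) meet; the alkoxide oxygen adds to the aryne carbon that becomes C8a, and the C4a aryl anion so formed adds to the aldehyde carbon C4. The closest known reaction types are the aryne annulations of salicylaldehydes and salicylates (phenoxide addition, then attack of the aryl anion on the ortho carbonyl group, giving xanthols and xanthones) and the insertion of arynes into the O–H bond of aliphatic alcohols; new is the use of an aliphatic β-oxido aldehyde as the four-atom partner. Ring C closes in the 6-exo-trig mode, the attacking C4a and the carbonyl carbon C4 being linked by C8a, O1, C2 and C3. C2 and C3 are carried over from the aldol unchanged, since the new bond is made at oxygen and not at the benzylic carbon (retention), so the syn pair becomes the 2,3-cis pair; the new C4 carbinol centre is under substrate control only (a Cornforth-type alignment of C4=O against the C3–OBn dipole should favour 3,4-trans) and needs no control, because step 13 planarises C4. The regioselectivity needed is secured by the C5 benzyloxy group, whose inductive pull distorts the aryne, makes C8a the electrophilic terminus and stabilises the negative charge at the adjacent C4a. The chemoselectivity needed (capture of 15 by 16 before retro-aldol cleavage or α-epimerisation, ring closure before protonation) is served by a low stationary concentration of 15, by the absence of any O–H or acidic C–H donor (silyl ether in place of the alcohol, no acetonitrile) and by the high electrophilicity of the aldehyde.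

**Step 9**
Reactants: 18 (−)-epicatechin
Product: 19 5,7,3',4'-tetra-O-benzyl-(−)-epicatechin, (2R,3R)
Conditions: BnBr (4.2 equiv), K2CO3, DMF, 0 °C → rt, argon
Reagents that add atoms: benzyl bromide BrCc1ccccc1
Why: Williamson ether synthesis: K2CO3 deprotonates only the four phenols, so the aliphatic 3-OH stays free and C2 and C3 are untouched under inert gas at room temperature.

**Step 10**
Reactants: 19 5,7,3',4'-tetra-O-benzyl-(−)-epicatechin
Product: 20 (2R,3R,4S)-5,7-bis(benzyloxy)-2-[3,4-bis(benzyloxy)phenyl]-4-(2-ethoxyethoxy)-3,4-dihydro-2H-chromen-3-ol (4β ether)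
Conditions: DDQ, 2-ethoxyethanol, CH2Cl2, 0 °C → rt
Reagents that add atoms: 2-ethoxyethanol CCOCCO
Why: DDQ benzylic oxidation: hydride abstraction from C4 gives a cation stabilised by the 5,7-dioxygenated ring A, which the alcohol captures from the β face, anti to the axial 3α-OH, as is established for this substrate class.

**Step 11**
Reactants: 21 benzyl acetate
Product: 23 1-(benzyloxy)-1-(tert-butyldimethylsilyloxy)ethene, via lithium enolate 22 (not isolated)
Conditions: LiN(i-Pr)2, THF, −78 °C; t-BuMe2SiCl, DMPU, −78 °C → rt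
Reagents that add atoms: tert-butyldimethylsilyl chloride CC(C)(C)[Si](C)(C)Cl
Why: Kinetic ester enolate formation and O-silylation, the bulky silyl chloride in a polar cosolvent favouring O- over C-silylation.

**Step 12**
Reactants: 20 4β-(2-ethoxyethoxy) ether; 23 ketene silyl acetal
Product: 24 benzyl 2-{(2R,3R,4S)-5,7-bis(benzyloxy)-2-[3,4-bis(benzyloxy)phenyl]-3-hydroxy-3,4-dihydro-2H-chromen-4-yl}acetate (4β side chain)
Conditions: 23 (3 equiv), TMSOTf (0.2 equiv), CH2Cl2, −78 °C
Reagents that add atoms: none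
Why: Mukaiyama-type SN1 alkylation of a benzylic ether: TMSOTf ionises the C4 ether to the ring-A-stabilised cation, and the far more nucleophilic ketene silyl acetal adds from the β face, anti to the axial 3α-OH, which sets the 4β (4S) centre.

**Step 13**
Reactants: 17 upper flavan-4-ol; 24 lower unit ester
Product: 25 benzyl ester of 3,5,7,3',4'-penta-O-benzylepicatechin-(4β→8)-5,7,3',4'-tetra-O-benzyl-4β-carboxymethylepicatechin
Conditions: 24 (2.5 equiv, excess recovered), Yb(OTf)3 (0.2 equiv), 4 Å molecular sieves, CH2Cl2, 0 °C → rt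
Reagents that add atoms: none
Why: Cationic Friedel–Crafts interflavan condensation, the standard way to 4→8 procyanidins: the Lewis acid ionises the C4–OH of either epimer of 17 to a cation stabilised by the 5,7-dioxygenated ring A, and the most nucleophilic position C8 of 24 attacks from the β face, anti to the axial 3α-benzyloxy group, which sets the 3,4-trans (4R) centre.

**Step 14**
Reactants: 25 protected dimer
Product: 26 (−)-epicatechin-(4β→8)-4β-carboxymethyl-(−)-epicatechin (CNP0190976.1)
Conditions: H2 (1 atm), Pd(OH)2/C, THF–MeOH–H2O, rt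
Reagents that add atoms: none
Why: Catalytic hydrogenolysis of nine benzyl ethers and one benzyl ester under neutral conditions, which is known to leave the interflavan bond, the benzylic C2–O1 bonds and all six stereocentres of procyanidin-type dimers intact.

**Compound list**
1 | 3,5-bis(benzyloxy)phenol | Oc1cc(OCc2ccccc2)cc(OCc2ccccc2)c1 | starting material
2 | 2-bromo-3,5-bis(benzyloxy)phenol | Oc1cc(OCc2ccccc2)cc(OCc2ccccc2)c1Br | intermediate
3 | [2-bromo-3,5-bis(benzyloxy)phenoxy]trimethylsilane | C[Si](C)(C)Oc1cc(OCc2ccccc2)cc(OCc2ccccc2)c1Br | intermediate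
4 | lithium 3,5-bis(benzyloxy)-2-(trimethylsilyl)phenolate | [Li+].[O-]c1cc(OCc2ccccc2)cc(OCc2ccccc2)c1[Si](C)(C)C | intermediate
5 | 3,5-bis(benzyloxy)-2-(trimethylsilyl)phenyl trifluoromethanesulfonate | C[Si](C)(C)c1c(OS(=O)(=O)C(F)(F)F)cc(OCc2ccccc2)cc1OCc1ccccc1 | intermediate
6 | (S)-4-benzyloxazolidin-2-one | O=C1N[C@@H](Cc2ccccc2)CO1 | starting material
7 | (benzyloxy)acetyl chloride | O=C(Cl)COCc1ccccc1 | starting material
8 | (S)-4-benzyl-3-[(benzyloxy)acetyl]oxazolidin-2-one | O=C(COCc1ccccc1)N1C(=O)OC[C@@H]1Cc1ccccc1 | intermediate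
9 | 3,4-bis(benzyloxy)benzaldehyde | O=Cc1ccc(OCc2ccccc2)c(OCc2ccccc2)c1 | starting material
10 | Z-dibutylboron enolate of 8 | CCCCB(CCCC)O/C(=C\OCc1ccccc1)N1C(=O)OC[C@@H]1Cc1ccccc1 | intermediate
11 | (S)-4-benzyl-3-{(2S,3R)-2-(benzyloxy)-3-[3,4-bis(benzyloxy)phenyl]-3-hydroxypropanoyl}oxazolidin-2-one | O=C(N1C(=O)OC[C@@H]1Cc1ccccc1)[C@@H](OCc1ccccc1)[C@H](O)c1ccc(OCc2ccccc2)c(OCc2ccccc2)c1 | intermediate
12 | (2S,3R)-2-(benzyloxy)-3-[3,4-bis(benzyloxy)phenyl]-3-hydroxy-N-methoxy-N-methylpropanamide | CON(C)C(=O)[C@@H](OCc1ccccc1)[C@H](O)c1ccc(OCc2ccccc2)c(OCc2ccccc2)c1 | intermediate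
13 | (2S,3R)-2-(benzyloxy)-3-[3,4-bis(benzyloxy)phenyl]-N-methoxy-N-methyl-3-(triethylsilyloxy)propanamide | CON(C)C(=O)[C@@H](OCc1ccccc1)[C@H](O[Si](CC)(CC)CC)c1ccc(OCc2ccccc2)c(OCc2ccccc2)c1 | intermediate
14 | (2S,3R)-2-(benzyloxy)-3-[3,4-bis(benzyloxy)phenyl]-3-(triethylsilyloxy)propanal | O=C[C@@H](OCc1ccccc1)[C@H](O[Si](CC)(CC)CC)c1ccc(OCc2ccccc2)c(OCc2ccccc2)c1 | intermediate
15 | potassium (1R,2S)-2-(benzyloxy)-1-[3,4-bis(benzyloxy)phenyl]-3-oxopropan-1-olate | O=C[C@@H](OCc1ccccc1)[C@H]([O-])c1ccc(OCc2ccccc2)c(OCc2ccccc2)c1.[K+] | intermediate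
16 | 3,5-bis(benzyloxy)benzyne (1,2-didehydro-3,5-bis(benzyloxy)benzene) | C1#CC(OCc2ccccc2)=CC(OCc2ccccc2)=C1 | intermediate
17 | (2R,3R)-3,5,7-tris(benzyloxy)-2-[3,4-bis(benzyloxy)phenyl]-3,4-dihydro-2H-chromen-4-ol, 2,3-cis, C4 epimers | OC1c2c(OCc3ccccc3)cc(OCc3ccccc3)cc2O[C@H](c2ccc(OCc3ccccc3)c(OCc3ccccc3)c2)[C@@H]1OCc1ccccc1 | intermediate
18 | (−)-epicatechin, (2R,3R) | C1c2c(O)cc(O)cc2O[C@H](c2ccc(O)c(O)c2)[C@@H]1O | starting material
19 | 5,7,3',4'-tetra-O-benzyl-(−)-epicatechin | C1c2c(OCc3ccccc3)cc(OCc3ccccc3)cc2O[C@H](c2ccc(OCc3ccccc3)c(OCc3ccccc3)c2)[C@@H]1O | intermediate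
20 | (2R,3R,4S)-5,7,3',4'-tetra-O-benzyl-4β-(2-ethoxyethoxy)epicatechin | CCOCCO[C@H]1c2c(OCc3ccccc3)cc(OCc3ccccc3)cc2O[C@H](c2ccc(OCc3ccccc3)c(OCc3ccccc3)c2)[C@@H]1O | intermediate
21 | benzyl acetate | CC(=O)OCc1ccccc1 | starting material
22 | lithium enolate of benzyl acetate | [Li+].[O-]C(=C)OCc1ccccc1 | intermediate
23 | 1-(benzyloxy)-1-(tert-butyldimethylsilyloxy)ethene | C=C(OCc1ccccc1)O[Si](C)(C)C(C)(C)C | intermediate
24 | benzyl 2-{(2R,3R,4S)-5,7-bis(benzyloxy)-2-[3,4-bis(benzyloxy)phenyl]-3-hydroxy-3,4-dihydro-2H-chromen-4-yl}acetate | O=C(C[C@H]1c2c(OCc3ccccc3)cc(OCc3ccccc3)cc2O[C@H](c2ccc(OCc3ccccc3)c(OCc3ccccc3)c2)[C@@H]1O)OCc1ccccc1 | intermediate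
25 | protected dimer, upper unit (2R,3R,4R), lower unit (2R,3R,4S), 4β→8 linked, ten benzyl groups | O=C(C[C@H]1c2c(OCc3ccccc3)cc(OCc3ccccc3)c([C@H]3c4c(OCc5ccccc5)cc(OCc5ccccc5)cc4O[C@H](c4ccc(OCc5ccccc5)c(OCc5ccccc5)c4)[C@@H]3OCc3ccccc3)c2O[C@H](c2ccc(OCc3ccccc3)c(OCc3ccccc3)c2)[C@@H]1O)OCc1ccccc1 | intermediate
26 | (−)-epicatechin-(4β→8)-4β-carboxymethyl-(−)-epicatechin | O=C(O)C[C@H]1c2c(O)cc(O)c([C@H]3c4c(O)cc(O)cc4O[C@H](c4ccc(O)c(O)c4)[C@@H]3O)c2O[C@H](c2ccc(O)c(O)c2)[C@@H]1O | target

**Step count and risks**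
Total step count: 14.
Longest linear sequence: 8 steps (3, 4, 5, 6, 7, 8, 13, 14).

**Steps most likely to fail**

**Step 8.** Several processes could defeat the annulation:
- retro-aldol cleavage, β-elimination or α-epimerisation of the β-oxido aldehyde before it meets the aryne;
- protonation of the aryl anion before ring closure;
- arylation of the product alkoxide by a second aryne.

The fallback makes the same two bonds one after the other by known reactions. It sets out from Weinreb amide 12 and triflate 5. Aryne insertion into the O–H bond of the free secondary alcohol (KF, 18-crown-6, THF, 0 °C) should give the 3,5-bis(benzyloxy)phenyl ether of the Weinreb amide F1. Reduction with i-Bu2AlH (THF, −78 °C) should give the aryloxy aldehyde F2. A chelation-activated intramolecular Friedel–Crafts hydroxyalkylation (MgBr2·OEt2, CH2Cl2, −40 °C) then closes C4a–C4 at either of the two equivalent ortho positions of the phloroglucinol triether. The route is rejoined at 17.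

**Step 13.** The C4 cation could condense with the free C8 or C6 position of a second molecule of 17 (oligomerisation), or it could attack C6 instead of C8 of 24.

The fallback is halogen capping of the electrophile. It sets out from 17. NBS (CH2Cl2, −78 °C) should brominate C8 to give the 8-bromo flavan-4-ol F3, whose ring A is blocked and deactivated. Coupling with 24 under Yb(OTf)3 catalysis should then give the 8-bromo protected dimer F4 without self-condensation. Hydrogenolysis (H2, Pd(OH)2/C, Et3N, THF–MeOH) removes the bromine together with the benzyl groups. The route is rejoined at 26.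

**Step 12.** Silyl transfer from the ketene acetal to the free 3-hydroxyl group could consume the reagent. The C4 cation could also condense with ring A of a second molecule, or β-facial selectivity could erode.

The fallback builds the side chain by oxidative degradation of an allyl group. It sets out from 20. Hosomi–Sakurai allylation (allyltrimethylsilane, BF3·OEt2, CH2Cl2, −78 °C) should give the 4β-allyl compound F5. Lemieux–Johnson cleavage (OsO4 cat., NaIO4, 2,6-lutidine, dioxane–H2O) should give the aldehyde F6. Pinnick oxidation (NaClO2, NaH2PO4, 2-methyl-2-butene, t-BuOH–H2O) should give the acid F7. Esterification (BnBr, K2CO3, DMF) rejoins the route at 24.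

**Further compounds**
F1 | step 8 | (2S,3R)-2-(benzyloxy)-3-[3,4-bis(benzyloxy)phenyl]-3-[3,5-bis(benzyloxy)phenoxy]-N-methoxy-N-methylpropanamide | CON(C)C(=O)[C@@H](OCc1ccccc1)[C@H](Oc1cc(OCc2ccccc2)cc(OCc2ccccc2)c1)c1ccc(OCc2ccccc2)c(OCc2ccccc2)c1
F2 | step 8 | (2S,3R)-2-(benzyloxy)-3-[3,4-bis(benzyloxy)phenyl]-3-[3,5-bis(benzyloxy)phenoxy]propanal | O=C[C@@H](OCc1ccccc1)[C@H](Oc1cc(OCc2ccccc2)cc(OCc2ccccc2)c1)c1ccc(OCc2ccccc2)c(OCc2ccccc2)c1
F3 | step 13 | (2R,3R)-8-bromo-3,5,7-tris(benzyloxy)-2-[3,4-bis(benzyloxy)phenyl]-3,4-dihydro-2H-chromen-4-ol, C4 epimers | OC1c2c(OCc3ccccc3)cc(OCc3ccccc3)c(Br)c2O[C@H](c2ccc(OCc3ccccc3)c(OCc3ccccc3)c2)[C@@H]1OCc1ccccc1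
F4 | step 13 | 8-bromo analogue of 25 (bromine on C8 of the upper unit) | O=C(C[C@H]1c2c(OCc3ccccc3)cc(OCc3ccccc3)c([C@H]3c4c(OCc5ccccc5)cc(OCc5ccccc5)c(Br)c4O[C@H](c4ccc(OCc5ccccc5)c(OCc5ccccc5)c4)[C@@H]3OCc3ccccc3)c2O[C@H](c2ccc(OCc3ccccc3)c(OCc3ccccc3)c2)[C@@H]1O)OCc1ccccc1
F5 | step 12 | (2R,3R,4S)-4-allyl-5,7-bis(benzyloxy)-2-[3,4-bis(benzyloxy)phenyl]-3,4-dihydro-2H-chromen-3-ol | C=CC[C@H]1c2c(OCc3ccccc3)cc(OCc3ccccc3)cc2O[C@H](c2ccc(OCc3ccccc3)c(OCc3ccccc3)c2)[C@@H]1O
F6 | step 12 | 2-{(2R,3R,4S)-5,7-bis(benzyloxy)-2-[3,4-bis(benzyloxy)phenyl]-3-hydroxy-3,4-dihydro-2H-chromen-4-yl}acetaldehyde | O=CC[C@H]1c2c(OCc3ccccc3)cc(OCc3ccccc3)cc2O[C@H](c2ccc(OCc3ccccc3)c(OCc3ccccc3)c2)[C@@H]1O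
F7 | step 12 | 2-{(2R,3R,4S)-5,7-bis(benzyloxy)-2-[3,4-bis(benzyloxy)phenyl]-3-hydroxy-3,4-dihydro-2H-chromen-4-yl}acetic acid | O=C(O)C[C@H]1c2c(OCc3ccccc3)cc(OCc3ccccc3)cc2O[C@H](c2ccc(OCc3ccccc3)c(OCc3ccccc3)c2)[C@@H]1O
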